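The easy step is the substrate column of the elm run, read beside the charges of the new flasks.

| flask | substrate | reagent | temperature | remark | time |
|---|---|---|---|---|---|
| elm | 0.50 M | 3 M | −20 °C | run made earlier |  |
| Sunday's | 1.0 M | 3.00 M | −20 °C |  | 10 min |
| Tuesday's | 1.0 M | 3.00 M | −40 °C |  | 10 min |
| Monday's | 1.0 M | 3.00 M | 0 °C |  | 10 min |

elm run (percent of the substrate charged)

| time / s | target / % | substrate / % |
|---|---|---|
| 10.0 | 0.5 | 75.3 |
| 15.0 | 2.1 | 66.6 |
| 25.0 | 4.6 | 51.4 |
| 40.0 | 11.0 | 34.8 |
| 50.0 | 14.8 | 27.0 |
| 60.0 | 17.6 | 21.0 |

(each reading ± 0.3 percentage points)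

- the flask with the highest amount of target, in percent of the substrate charged ("all alike" if they lie within 1.5 percentage points) (Sunday's / Tuesday's / Monday's / all alike)
- final target, as a percentage of the substrate charged, in Sunday's
- final target, as a percentage of the substrate charged, in Tuesday's
- final target, as a percentage of the substrate charged, in Monday's

- steps thought possible: substrate + reagent -> intermediate + released group; intermediate <-> target; intermediate <-> isomer of the product; reagent -> decomposition product; target + released group -> side product
- the earlier runs do not show what temperature does; that part of a forecast is a guess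

At 60.0 s elm holds 21.0 % substrate. Each substrate lost takes one reagent, so the integrated second-order law gives k = 0.00946 M⁻¹ s⁻¹, the second-order constant of the attack of reagent on substrate. In Sunday's flask, by this reckoning of my own, c(substrate) starts down at 1.70 M min⁻¹. The knee, where half of the charge has reacted, comes at 0.450 min. Beyond it c(reagent) levels toward 66.7 % of its charge, and the substrate tail has a lifetime of 0.881 min. At 10 min, which is 11.4 lifetimes, the curve lies on the baseline at <0.001 % of the charge.

Target starts with a lag and then climbs in elm at 0.223 min⁻¹ of the charge, a slope taken over here for Sunday's. At the knee substrate still falls faster than target rises. The two slopes cross near 19.6 % substrate, about 1.16 min into Sunday's. At that slope the full charge needs 4.48 min, less than the 10 min allowed, so Sunday's should end on a plateau. Its height is a share of the pool, and elm never read isomer, so this reckoning gives a shape and no level.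

The forecast names Sunday's as the best flask, with 34 % there, 23 % in Tuesday's and 30 % in Monday's, on the grounds of “a ceiling near 38%, the remainder going to isomer”.

The flask with most target is Sunday's, at 55.7 %, against 16.8 % in Tuesday's and 23.6 % in Monday's.

    substrate + reagent → intermediate + released group (k = 0.00940 M⁻¹ s⁻¹, Ea = 40.0 kJ mol⁻¹)
    intermediate ⇌ target (K = 9.20, k = 0.00800 s⁻¹, Ea = 68.0 kJ mol⁻¹, ΔH = −54.0 kJ mol⁻¹)
    intermediate ⇌ isomer of the product (K = 2.20, k = 0.00490 s⁻¹, Ea = 77.0 kJ mol⁻¹, ΔH = −18.0 kJ mol⁻¹)
    reagent → decomposition product (k = 6.70 × 10⁻⁶ s⁻¹, Ea = 77.0 kJ mol⁻¹)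
    target + released group → side product (k = 4.50 × 10⁻⁴ M⁻¹ s⁻¹, Ea = 53.0 kJ mol⁻¹)
    (constants at −20 °C)

At 0.453 min, close to the reckoned knee 0.450 min, intermediate in Sunday's is made 2.26 times faster than it is used up. In a neighbouring flask like Sunday's but with 2.5 M of substrate, k leaves 1.02 % of the charge as substrate at 10 min, and that flask holds 1.1 %.

The runs are calculated from invented constants; the scatter is artificial.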